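**Plan**

1. Numbering is that of the octalin core (C1 quaternary, C2 sec-butyl, C3=C4, C5 OH, C6 ester, C8 methyl); β is the face of H-8a, α the face of H-4a.
2. Retrosynthesis: cut the C6 ester (cyclic anhydride) and the CH2–CH2O bond of the side chain; return the C3=C4 alkene and H-2 to a C2=C3–C4=O enone (reductive 1,3-transposition).
3. Ring A is then cut at C4–C4a and C1–C2 together: C1 and C4a are each α to a carbonyl (acetyl C=O, C5=O) on either side of C8a, so a 1,5-diketone bis-enol ether can take up C4–C3–C2 as an alkynal (C4 aldehyde carbon, C2 alkyne terminus).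
4. The bis-enol ether is released regiospecifically from a temporary cyclopropane (C1 bridging C4a and C8a) built on (R)-4-methylcyclohexenone, which is ring B.
5. Forward: ring B, cyclopropane, bis(silyl enol ether), ring A by aldol/6-endo carbocyclisation, then O at C6, reduction at C5, enone, transposition, side chain, ester, desilylation.
6. Stereochemistry: C8 and the sec-butyl centre are bought; C8a anti to the C8 methyl; C4a anti to the C8a substituent; C1 by allylic 1,3-strain in the ring closure; C6 by L-proline and axial attack; C5 by axial hydride; C2 by suprafacial diazene hydrogen transfer after axial hydride attack at C4; Z-alkene from the anhydride ring.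

Key step: step 8

Assumption: (R)-2-methylbutanoic acid and (R)-4-methylcyclohex-2-en-1-one are taken as purchasable in enantiopure form.

**Route**

Step 1
Reactants: 1 (R)-2-methylbutanoic acid
Product: 2 (R)-2-methylbutan-1-ol
Conditions: LiAlH4, Et2O, 0 to 35 °C; aqueous NaOH work-up
Reagents that add atoms: none
Why: LiAlH4 reduction of a carboxylic acid, under which the non-enolisable stereocentre should be retained.

Step 2
Reactants: 2 (R)-2-methylbutan-1-ol
Product: 3 (R)-2-methylbutanal
Conditions: TEMPO (10 mol%), PhI(OAc)2, CH2Cl2, 23 °C; used as a solution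
Reagents that add atoms: none
Why: TEMPO/PhI(OAc)2 oxidation stops at the aldehyde under non-basic conditions, so the α-stereocentre should not epimerise.

Step 3
Reactants: 3 (R)-2-methylbutanal
Product: 4 (R)-1,1-dibromo-3-methylpent-1-ene
Conditions: CBr4, PPh3, CH2Cl2, 0 °C
Reagents that add atoms: carbon tetrabromide, BrC(Br)(Br)Br
Why: First stage of the Corey–Fuchs reaction (Wittig-type dibromo-olefination), neutral and cold enough to leave the α-centre intact.

Step 4
Reactants: 4 (R)-1,1-dibromo-3-methylpent-1-ene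
Product: 6 (R)-4-methylhex-2-ynal, via lithium acetylide 5 (not isolated)
Conditions: n-BuLi (2.1 equiv), THF, −78 °C; DMF, −78 to 0 °C; inverse quench into cold 1 M HCl
Reagents that add atoms: N,N-dimethylformamide, CN(C)C=O
Why: Second stage of the Corey–Fuchs reaction (Br/Li exchange, Fritsch–Buttenberg–Wiechell shift, deprotonation) followed by formylation of the acetylide, the acidic inverse quench preventing amine addition to the ynal.

Step 5
Reactants: 7 3-bromobutan-2-one (racemic)
Product: 8 dimethyl(3-oxobutan-2-yl)sulfonium bromide (racemic)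
Conditions: Me2S, acetone, 23 °C
Reagents that add atoms: dimethyl sulfide, CSC
Why: SN2 alkylation of a sulfide by an α-bromo ketone gives the crystalline sulfonium salt.

Step 6
Reactants: 9 (R)-4-methylcyclohex-2-en-1-one; 8 dimethyl(3-oxobutan-2-yl)sulfonium bromide
Product: 11 (5R)-7-acetyl-5,7-dimethylbicyclo[4.1.0]heptan-2-one (cyclopropane cis-fused and anti to the 5-methyl; either configuration at C7), via sulfonium ylide 10 (not isolated)
Conditions: K2CO3 (powder), MeCN, 40 °C
Reagents that add atoms: none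
Why: Corey–Chaykovsky cyclopropanation (Michael-initiated ring closure) of an enone with a keto-stabilised sulfonium ylide, whose carbon should add to C8a anti to the C8 methyl before 3-exo-tet closure at C4a (the configuration at the acetyl-bearing carbon is lost in step 7).

Step 7
Reactants: 11 (5R)-7-acetyl-5,7-dimethylbicyclo[4.1.0]heptan-2-one
Product: 13 bis(triethylsilyl enol ether) of (3,4-trans,4R)-4-methyl-3-(3-oxobutan-2-yl)cyclohexanone (ring enol ether C4a=C5, side-chain enol ether C1=C(OSiEt3)CH3), via dilithium bis-enolate 12 (not isolated)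
Conditions: Li (2.2 equiv), NH3/THF, −78 °C; NH3 evaporated; Et3SiCl, Et3N, THF, −78 to 0 °C
Reagents that add atoms: chlorotriethylsilane, CC[Si](Cl)(CC)CC
Why: Dissolving-metal reductive cleavage of a cyclopropyl ketone: the C1–C4a bond overlaps with both carbonyl π systems, so strain-releasing two-electron cleavage should give the 1,5-diketone bis-enolate regiospecifically, which is O-silylated.

Step 8
Reactants: 13 bis(triethylsilyl enol ether); 6 (R)-4-methylhex-2-ynal
Product: 15 1β-acetyl-2-[(R)-butan-2-yl]-1α,8β-dimethyl-4-(triethylsilyloxy)-1,4,4a,5,6,7,8,8a-octahydronaphthalen-5-one (C2=C3 alkene, H-4a α, H-8a β, both C4 epimers), via aldol silyl ether 14 (not isolated)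
Conditions: HNTf2 (2 mol%), CH2Cl2, −78 °C; then 2,6-di-tert-butyl-4-methylpyridine (5 mol%), [(2-di-tert-butylphosphino-2',4',6'-triisopropylbiphenyl)Au(NCMe)]SbF6 (5 mol%), MeOH (1.5 equiv), −20 to 23 °C
Reagents that add atoms: none
Why: Proposed new method: Et3SiNTf2 formed from HNTf2 catalyses a Mukaiyama aldol addition of the less hindered ring enol ether to the aldehyde of 6 (C4a–C4 bond, silyl transfer to O4), and the cationic monovalent gold complex then activates the C2≡C3 alkyne of 14 for anti attack by the remaining enol ether carbon C1 at C2, methanol taking the silyl group and protonating the vinylgold at C3. The closest known reactions are the silyl triflimide-catalysed Mukaiyama aldol and the gold-catalysed carbocyclisation of silyl enol ethers onto alkynes, here run in tandem as a formal [3+3] annulation of a 1,3-bis-enol ether with an alkynal. Ring A closes by 6-endo-dig attack (enol ether exo to the new ring). C4a is set by approach of the aldehyde anti to the pseudoaxial C8a substituent, C1 by allylic 1,3-strain (H-8a eclipses the enol double bond, so the alkyne tethered through C4a meets the face that leaves the methyl α and the acetyl β), and C4 forms as both epimers, which converge in step 11. The step needs site selection between the two enol ethers, 6-endo over 5-exo closure and C- over carbonyl-O-attack on the alkyne; these should be secured by the hindrance of the tetrasubstituted α-branched enol ether toward intermolecular attack, by the trans-diequatorial tether (5-exo closure would give a trans-hydrindane), the inductive effect of O4 on C3 and the bulky biarylphosphine, and by the higher nucleophilicity of an enol ether compared with a ketone oxygen.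

Step 9
Reactants: 15 octalinone silyl ether
Product: 17 6α-[N-acetyl(phenyl)aminooxy] derivative of 15, via anilinooxy ketone 16 (not isolated)
Conditions: L-proline (30 mol%), PhNO (1.2 equiv, slow addition), DMF, 0 °C; then pyridine, Ac2O, DMAP (5 mol%), 0 to 23 °C
Reagents that add atoms: nitrosobenzene, O=Nc1ccccc1; acetic anhydride, CC(=O)OC(C)=O
Why: Proline-catalysed α-aminoxylation (O-selective nitroso aldol) through the less substituted C5=C6 enamine, the C6–O bond forming axially on the α face as favoured both by L-proline and by the chair, followed by N-acetylation to mask the oxidisable N–H.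

Step 10
Reactants: 17 6α-[N-acetyl(phenyl)aminooxy] ketone
Product: 19 4,5α-diol (5β-H; C4 epimers), via C5 alcohol 18 (not isolated)
Conditions: NaBH4, MeOH/THF, −78 °C; then PPTS, MeOH, 23 °C
Reagents that add atoms: none
Why: NaBH4 reduction of the activated α-oxy cyclohexanone by axial attack on the β face, anti to the axial C6–O bond, should give the equatorial 5α-alcohol while the neopentyl methyl ketone reacts far more slowly, and acid methanolysis then removes the allylic silyl ether.

Step 11
Reactants: 19 4,5α-diol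
Product: 20 1β-acetyl-2-[(R)-butan-2-yl]-5α-hydroxy-6α-[N-acetyl(phenyl)aminooxy]-1α,8β-dimethyl-4a,5,6,7,8,8a-hexahydronaphthalen-4(1H)-one
Conditions: MnO2 (activated, excess), CH2Cl2, 23 °C
Reagents that add atoms: none
Why: MnO2 oxidises only the allylic C4 alcohol, so both C4 epimers should converge on one enone.

Step 12
Reactants: 20 enone
Product: 23 1β-acetyl-2β-[(R)-butan-2-yl]-5α-hydroxy-6α-[N-acetyl(phenyl)aminooxy]-1α,8β-dimethyl-1,2,4a,5,6,7,8,8a-octahydronaphthalene (C3=C4 alkene, H-2 α), via tosylhydrazone 21 (not isolated), via allylic diazene 22 (not isolated)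
Conditions: TsNHNH2 (1.05 equiv), THF, 23 °C; then catecholborane, CHCl3, 0 °C; then NaOAc·3H2O, 60 °C
Reagents that add atoms: none
Why: Caglioti-type reductive 1,3-transposition of an enone tosylhydrazone: hydride should add to C4 axially on the β face (anti to the axial C1 methyl), sulfinate loss gives the 4α-diazene, and its retro-ene loss of N2 delivers hydrogen suprafacially to C2 on the α face while the alkene moves to C3=C4, as Δ4-3-keto steroid tosylhydrazones give 5β-Δ3-olefins.

Step 13
Reactants: 23 Δ3-octalin methyl ketone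
Product: 24 5α-triethylsilyl ether of 23 with the acetyl group as its triethylsilyl enol ether
Conditions: Et3SiOTf (2.5 equiv), Et3N, CH2Cl2, −78 to 0 °C
Reagents that add atoms: triethylsilyl trifluoromethanesulfonate, CC[Si](CC)(CC)OS(=O)(=O)C(F)(F)F
Why: Silyl triflate/amine silylation protects the C5 alcohol and converts the methyl ketone, enolisable on one side only, into its enol ether.

Step 14
Reactants: 24 enol silyl ether
Product: 25 5α-triethylsilyl ether bearing the 1β-[3-(triisopropylsilyloxy)propanoyl] side chain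
Conditions: iPr3SiOCH2Cl, ZnBr2 (10 mol%), CH2Cl2, −40 to 0 °C
Reagents that add atoms: (triisopropylsiloxy)methyl chloride, ClCO[Si](C(C)C)(C(C)C)C(C)C
Why: Mukaiyama-type alkylation of a silyl enol ether with an α-chloro ether installs the protected hydroxymethyl carbon.

Step 15
Reactants: 25 N-acetyl(phenyl)aminooxy compound
Product: 26 6α-alcohol (O5 and the primary oxygen still silylated)
Conditions: SmI2 (2.5 equiv), THF/MeOH, −78 °C
Reagents that add atoms: none
Why: SmI2 cleaves the N–O bond of the N-acyl-N-aryl alkoxyamine by single-electron transfer and should free only the C6 hydroxyl.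

Step 16
Reactants: 27 3-methylglutaconic acid (E/Z mixture)
Product: 28 3-methylglutaconic anhydride (4-methyl-2H-pyran-2,6(3H)-dione)
Conditions: Ac2O, 100 °C; distillation
Reagents that add atoms: none
Why: Dehydration of the diacid to the six-membered cyclic anhydride, on which both alkene isomers should converge because ring closure needs the cis arrangement and the acid isomerises under the conditions.

Step 17
Reactants: 26 6α-alcohol; 28 3-methylglutaconic anhydride
Product: 29 5-O-triethylsilyl, O-triisopropylsilyl bis-ether of tandyukisin D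
Conditions: 28 (excess), toluene, 4 Å molecular sieves, 70 °C
Reagents that add atoms: none
Why: Alcoholysis of the cyclic anhydride at its non-conjugated, more electrophilic carbonyl should give the half ester with the free conjugated acid, the ring fixing the Z geometry.

Step 18
Reactants: 29 bis-silyl ether
Product: 30 tandyukisin D
Conditions: HF·pyridine, pyridine/THF, 0 to 23 °C
Reagents that add atoms: none
Why: Fluoride cleavage of both silyl ethers under buffered, weakly acidic conditions should avoid acyl migration and β-elimination.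

**Compound list**

1 | (R)-2-methylbutanoic acid | CC[C@@H](C)C(=O)O | starting material
2 | (R)-2-methylbutan-1-ol | CC[C@@H](C)CO | intermediate
3 | (R)-2-methylbutanal | CC[C@@H](C)C=O | intermediate
4 | (R)-1,1-dibromo-3-methylpent-1-ene | CC[C@@H](C)C=C(Br)Br | intermediate
5 | lithium (R)-3-methylpent-1-yn-1-ide (not isolated) | CC[C@@H](C)C#[C-].[Li+] | intermediate
6 | (R)-4-methylhex-2-ynal | CC[C@@H](C)C#CC=O | intermediate
7 | 3-bromobutan-2-one (racemic) | CC(Br)C(C)=O | starting material
8 | dimethyl(3-oxobutan-2-yl)sulfonium bromide (racemic) | CC(C(C)=O)[S+](C)C.[Br-] | intermediate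
9 | (R)-4-methylcyclohex-2-en-1-one | C[C@@H]1CCC(=O)C=C1 | starting material
10 | dimethylsulfonium 3-oxobutan-2-ylide (not isolated) | C[C-](C(C)=O)[S+](C)C | intermediate
11 | (5R)-7-acetyl-5,7-dimethylbicyclo[4.1.0]heptan-2-one, cyclopropane anti to the 5-methyl, C7 unspecified | C[C@@H]1CCC(=O)[C@@H]2[C@H]1C2(C)C(C)=O | intermediate
12 | dilithium bis-enolate of the 1,5-diketone (not isolated) | C[C@@H]1CCC([O-])=C[C@H]1C(C)=C(C)[O-].[Li+].[Li+] | intermediate
13 | bis(triethylsilyl enol ether) of (3,4-trans,4R)-4-methyl-3-(3-oxobutan-2-yl)cyclohexanone | C[C@@H]1CCC(O[Si](CC)(CC)CC)=C[C@H]1C(C)=C(C)O[Si](CC)(CC)CC | intermediate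
14 | aldol silyl ether: C4a carries CH(OSiEt3)–C≡C–sec-butyl trans to the C8a substituent, C5 ketone, side-chain enol ether intact, C4 epimers (not isolated) | CC[C@@H](C)C#CC(O[Si](CC)(CC)CC)[C@H]1C(=O)CC[C@@H](C)[C@@H]1C(C)=C(C)O[Si](CC)(CC)CC | intermediate
15 | 1β-acetyl-2-[(R)-butan-2-yl]-1α,8β-dimethyl-4-(triethylsilyloxy)-1,4,4a,5,6,7,8,8a-octahydronaphthalen-5-one, H-4a α, H-8a β, C4 epimers | CC[C@@H](C)C1=CC(O[Si](CC)(CC)CC)[C@H]2C(=O)CC[C@@H](C)[C@@H]2[C@@]1(C)C(C)=O | intermediate
16 | 6α-(phenylaminooxy) derivative of 15 (not isolated) | CC[C@@H](C)C1=CC(O[Si](CC)(CC)CC)[C@H]2C(=O)[C@H](ONc3ccccc3)C[C@@H](C)[C@@H]2[C@@]1(C)C(C)=O | intermediate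
17 | 6α-[N-acetyl(phenyl)aminooxy] derivative of 15 | CC[C@@H](C)C1=CC(O[Si](CC)(CC)CC)[C@H]2C(=O)[C@H](ON(C(C)=O)c3ccccc3)C[C@@H](C)[C@@H]2[C@@]1(C)C(C)=O | intermediate
18 | 5α-alcohol of 17 (not isolated) | CC[C@@H](C)C1=CC(O[Si](CC)(CC)CC)[C@H]2[C@H](O)[C@H](ON(C(C)=O)c3ccccc3)C[C@@H](C)[C@@H]2[C@@]1(C)C(C)=O | intermediate
19 | 4,5α-diol (C4 epimers) | CC[C@@H](C)C1=CC(O)[C@H]2[C@H](O)[C@H](ON(C(C)=O)c3ccccc3)C[C@@H](C)[C@@H]2[C@@]1(C)C(C)=O | intermediate
20 | 4-oxo enone with 5α-OH and 6α-[N-acetyl(phenyl)aminooxy] | CC[C@@H](C)C1=CC(=O)[C@H]2[C@H](O)[C@H](ON(C(C)=O)c3ccccc3)C[C@@H](C)[C@@H]2[C@@]1(C)C(C)=O | intermediate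
21 | C4 tosylhydrazone of 20 (not isolated) | CC[C@@H](C)C1=CC(=NNS(=O)(=O)c3ccc(C)cc3)[C@H]2[C@H](O)[C@H](ON(C(C)=O)c4ccccc4)C[C@@H](C)[C@@H]2[C@@]1(C)C(C)=O | intermediate
22 | 4α-diazenyl compound, H-4 β (not isolated) | CC[C@@H](C)C1=C[C@H](N=N)[C@H]2[C@H](O)[C@H](ON(C(C)=O)c3ccccc3)C[C@@H](C)[C@@H]2[C@@]1(C)C(C)=O | intermediate
23 | 1β-acetyl-2β-[(R)-butan-2-yl]-5α-hydroxy-6α-[N-acetyl(phenyl)aminooxy]-1α,8β-dimethyl-1,2,4a,5,6,7,8,8a-octahydronaphthalene | CC[C@@H](C)[C@H]1C=C[C@H]2[C@H](O)[C@H](ON(C(C)=O)c3ccccc3)C[C@@H](C)[C@@H]2[C@@]1(C)C(C)=O | intermediate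
24 | 5α-triethylsilyl ether of 23 with 1β-(1-triethylsilyloxyvinyl) group | CC[C@@H](C)[C@H]1C=C[C@H]2[C@H](O[Si](CC)(CC)CC)[C@H](ON(C(C)=O)c3ccccc3)C[C@@H](C)[C@@H]2[C@@]1(C)C(=C)O[Si](CC)(CC)CC | intermediate
25 | 5α-triethylsilyl ether with 1β-[3-(triisopropylsilyloxy)propanoyl] side chain | CC[C@@H](C)[C@H]1C=C[C@H]2[C@H](O[Si](CC)(CC)CC)[C@H](ON(C(C)=O)c3ccccc3)C[C@@H](C)[C@@H]2[C@@]1(C)C(=O)CCO[Si](C(C)C)(C(C)C)C(C)C | intermediate
26 | 6α-alcohol of 25 | CC[C@@H](C)[C@H]1C=C[C@H]2[C@H](O[Si](CC)(CC)CC)[C@H](O)C[C@@H](C)[C@@H]2[C@@]1(C)C(=O)CCO[Si](C(C)C)(C(C)C)C(C)C | intermediate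
27 | 3-methylglutaconic acid (3-methylpent-2-enedioic acid, E/Z mixture) | CC(CC(=O)O)=CC(=O)O | starting material
28 | 3-methylglutaconic anhydride (4-methyl-2H-pyran-2,6(3H)-dione) | CC1=CC(=O)OC(=O)C1 | intermediate
29 | 5-O-triethylsilyl, O-triisopropylsilyl bis-ether of tandyukisin D | CC[C@@H](C)[C@H]1C=C[C@H]2[C@H](O[Si](CC)(CC)CC)[C@H](OC(=O)C/C(C)=C\C(=O)O)C[C@@H](C)[C@@H]2[C@@]1(C)C(=O)CCO[Si](C(C)C)(C(C)C)C(C)C | intermediate
30 | tandyukisin D | CC[C@@H](C)[C@H]1C=C[C@H]2[C@H](O)[C@H](OC(=O)C/C(C)=C\C(=O)O)C[C@@H](C)[C@@H]2[C@@]1(C)C(=O)CCO | target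

**Step count and risks**

Total step count: 18. Longest linear sequence: 14 steps (1 to 6 in four steps, then steps 8 to 15, 17 and 18).

Steps most likely to fail:

Step 8. The aldol stage may choose the wrong enol ether. The gold stage may close 5-exo, cyclise through the C5 carbonyl oxygen towards a furan, or lose the hindered enol ether by protodesilylation before it cyclises. Fallback with known chemistry, setting out from 11 and coming back at 15: the dilithium bis-enolate 12 (Li, NH3/THF, then THF alone) is treated with 6 at −78 °C, where the less hindered ring enolate should add and any adduct of the tetrasubstituted enolate should revert, giving the dilithium aldolate F1. Et3SiCl/Et3N then gives 14, now isolated. A separate gold-catalysed 6-endo-dig carbocyclisation of the silyl enol ether onto the alkyne (same gold complex, MeOH, CH2Cl2) gives 15.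

Step 12. Hydride delivery to the hydrazone carbon may show poor facial selectivity, which would erode the configuration at C2, and the methyl ketone may compete in hydrazone formation or reduction. Fallback, setting out from 20 and coming back at 24:
- Et3SiCl/imidazole protects O5, giving the 5α-triethylsilyloxy enone F2.
- Luche reduction (NaBH4, CeCl3·7H2O, MeOH, −78 °C) by axial attack should give the equatorial 4α-alcohol F3, which can be purified from its epimer.
- ClCO2Me/pyridine gives the methyl carbonate F4.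
- Tsuji–Trost substitution with N-isopropylidene-N'-2-nitrobenzenesulfonyl hydrazine (Pd(PPh3)4, THF) at the less hindered terminus C4 with net retention gives the allylic sulfonyl hydrazone F5.
- Hydrolysis (CF3CH2OH/H2O, AcOH) releases the 4α-diazene F6, whose retro-ene loss of N2 gives the 5α-triethylsilyloxy Δ3-octalin F7 with H-2 α.
- Et3SiOTf/Et3N converts F7 into 24.

Step 17. Acylation of the hindered axial alcohol may be slow, the anhydride may be deprotonated and isomerise, or the alcohol may attack the conjugated carbonyl. Fallback, setting out from 26 and 28 and coming back at 30: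
- Allyl alcohol opens 28 to the allyl half ester F8.
- tert-Butyl 2,2,2-trichloroacetimidate esterifies the conjugated acid, giving the allyl tert-butyl diester F9.
- Pd(PPh3)4/morpholine removes the allyl group, giving the tert-butyl half ester acid F10.
- Steglich esterification (DCC, DMAP cat., CH2Cl2, 0 °C) of 26 with F10 gives the protected ester F11.
- Aqueous CF3CO2H in CH2Cl2 removes the tert-butyl ester and both silyl ethers to give 30.

Further compounds
F1 | step 8 | dilithium aldolate of 12 with 6 (alkoxide at C4, side-chain enolate) | CC[C@@H](C)C#CC([O-])[C@H]1C(=O)CC[C@@H](C)[C@@H]1C(C)=C(C)[O-].[Li+].[Li+]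
F2 | step 12 | 5α-triethylsilyl ether of enone 20 | CC[C@@H](C)C1=CC(=O)[C@H]2[C@H](O[Si](CC)(CC)CC)[C@H](ON(C(C)=O)c3ccccc3)C[C@@H](C)[C@@H]2[C@@]1(C)C(C)=O
F3 | step 12 | 4α-allylic alcohol of F2 | CC[C@@H](C)C1=C[C@H](O)[C@H]2[C@H](O[Si](CC)(CC)CC)[C@H](ON(C(C)=O)c3ccccc3)C[C@@H](C)[C@@H]2[C@@]1(C)C(C)=O
F4 | step 12 | 4α-methyl carbonate of F3 | CC[C@@H](C)C1=C[C@H](OC(=O)OC)[C@H]2[C@H](O[Si](CC)(CC)CC)[C@H](ON(C(C)=O)c3ccccc3)C[C@@H](C)[C@@H]2[C@@]1(C)C(C)=O
F5 | step 12 | 4α-[N-(2-nitrobenzenesulfonyl)-N'-isopropylidenehydrazinyl] compound | CC[C@@H](C)C1=C[C@H](N(N=C(C)C)S(=O)(=O)c3ccccc3[N+](=O)[O-])[C@H]2[C@H](O[Si](CC)(CC)CC)[C@H](ON(C(C)=O)c4ccccc4)C[C@@H](C)[C@@H]2[C@@]1(C)C(C)=O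
F6 | step 12 | 4α-diazenyl compound with 5α-triethylsilyloxy group | CC[C@@H](C)C1=C[C@H](N=N)[C@H]2[C@H](O[Si](CC)(CC)CC)[C@H](ON(C(C)=O)c3ccccc3)C[C@@H](C)[C@@H]2[C@@]1(C)C(C)=O
F7 | step 12 | 5α-triethylsilyl ether of 23 | CC[C@@H](C)[C@H]1C=C[C@H]2[C@H](O[Si](CC)(CC)CC)[C@H](ON(C(C)=O)c3ccccc3)C[C@@H](C)[C@@H]2[C@@]1(C)C(C)=O
F8 | step 17 | (Z)-5-(allyloxy)-3-methyl-5-oxopent-2-enoic acid | C=CCOC(=O)C/C(C)=C\C(=O)O
F9 | step 17 | 5-allyl 1-tert-butyl (Z)-3-methylpent-2-enedioate | C=CCOC(=O)C/C(C)=C\C(=O)OC(C)(C)C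
F10 | step 17 | (Z)-5-tert-butoxy-3-methyl-5-oxopent-3-enoic acid | OC(=O)C/C(C)=C\C(=O)OC(C)(C)C
F11 | step 17 | tert-butyl ester of 29 | CC[C@@H](C)[C@H]1C=C[C@H]2[C@H](O[Si](CC)(CC)CC)[C@H](OC(=O)C/C(C)=C\C(=O)OC(C)(C)C)C[C@@H](C)[C@@H]2[C@@]1(C)C(=O)CCO[Si](C(C)C)(C(C)C)C(C)C
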